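**Retrosynthetic overview**
1. Target ⇒ seco (Z)-enal carrying a 2-(methoxycarbonyl)allylsilane at C7: the C6–C7 bond and the lactone C–O bond are made last (organocatalytic macrocyclising Hosomi–Sakurai allylation, then lactonisation); the C8 ester is already in place.
2. Allylsilane ⇒ C7 aldehyde + silylated phosphonoacetate (HWE, C7=C11); C8 ester ⇒ secondary alcohol + (R)-2-methylbutanoic acid (asymmetric hydrogenation of tiglic acid).
3. 3(2H)-Furanone ⇒ α-hydroxy-γ-lactone + lithiated silyl ether of (Z)-3-methylpent-2-en-4-yn-1-ol (C1–C2 bond, then 5-endo-dig O–C3 closure); the Z C4=C5 alkene is bought.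
4. Hydroxy lactone ⇒ 1,1-dimethoxyacetone + ethyl pyruvate (organocatalytic cross-aldol sets C10; CBS reduction sets C8).
5. Ring order: temporary γ-lactone → furanone → ten-membered carbocycle (nine-membered oxa-bridged ring) → α-methylene-γ-lactone.

Labels: germacrane numbering is used — C1 ketone, C2=C3 furanone alkene (C3 bears the ring oxygen), C4 (methyl C15)=C5, C6 (lactone oxygen), C7, C8 (ester oxygen), C9, C10 (methyl C14, ring oxygen), C11(=C13), C12 lactone carbonyl.

Assumption: for the two catalysts without a close sense-of-induction precedent (steps 1 and 11) the antipode named in step 1 is taken to give the stated configuration (the other antipode would be swapped in after a test reaction), while step 11 is written for whichever antipode delivers the drawn product in a test reaction.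

**Route**

Step 1
Reactants: 1 1,1-dimethoxypropan-2-one (pyruvaldehyde dimethyl acetal); 2 ethyl pyruvate
Product: 3 ethyl (S)-2-hydroxy-5,5-dimethoxy-2-methyl-4-oxopentanoate
Conditions: 9-amino-9-deoxy-epi-quinine (10 mol %), 4-nitrobenzoic acid (20 mol %), 1 (5 equiv), 2 added over 12 h, toluene, 0 °C
Reagents that add atoms: none
Why: Direct asymmetric cross-aldol by enamine catalysis: the primary amine forms the enamine of 1 on its methyl side, the protonated quinuclidine binds the 1,2-dicarbonyl of 2, and attack on the Si face of the keto group sets C10 as S, while excess donor and slow addition hold back self-aldol of 2.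

Step 2
Reactants: 3 ethyl (S)-2-hydroxy-5,5-dimethoxy-2-methyl-4-oxopentanoate
Product: 5 (3S,5R)-5-(dimethoxymethyl)-3-hydroxy-3-methyldihydrofuran-2(3H)-one, via diol ester 4 (not isolated)
Conditions: 2-methyl-CBS-oxazaborolidine (20 mol %) of the handedness required for the 4R carbinol, BH3·SMe2 (2.0 equiv), THF, −30 °C, 3 added over 2 h; MeOH; then DBU (10 mol %), CH2Cl2, 23 °C
Reagents that add atoms: none
Why: Corey–Bakshi–Shibata reduction under catalyst control (the branched acetal carbon acts as the large group, and the catalyst enantiomer is chosen so that hydride reaches the face that gives the 4R carbinol, C8), then DBU-catalysed 5-exo-trig transesterification closes the γ-lactone that serves as acyl donor in step 4.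

Step 3
Reactants: 6 (Z)-3-methylpent-2-en-4-yn-1-ol
Product: 7 (Z)-triethyl[(3-methylpent-2-en-4-yn-1-yl)oxy]silane
Conditions: Et3SiCl (1.1 equiv), imidazole (1.5 equiv), CH2Cl2, 0 °C
Reagents that add atoms: chlorotriethylsilane, CC[Si](Cl)(CC)CC
Why: Standard silylation of a primary alcohol leaves the alkyne C–H as the only acidic site and keeps the Z-alkene; the triethylsilyl ether is chosen so that it falls off together with the acetal in step 7.

Step 4
Reactants: 5 (3S,5R)-5-(dimethoxymethyl)-3-hydroxy-3-methyldihydrofuran-2(3H)-one; 7 (Z)-triethyl[(3-methylpent-2-en-4-yn-1-yl)oxy]silane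
Product: 9 (S)-2-[(R)-2-hydroxy-3,3-dimethoxypropyl]-2-methyl-5-[(Z)-4-(triethylsilyloxy)but-2-en-2-yl]furan-3(2H)-one, via hydroxy ynone 8 (not isolated)
Conditions: 5, LiN(SiMe3)2 (1.05 equiv), THF, −78 °C; 7 (1.3 equiv) lithiated with n-BuLi (1.25 equiv), −78 to −40 °C; AcOH (2.4 equiv); then DBU (0.5 equiv), 23 °C
Reagents that add atoms: none
Why: Acetylide acylation by a lactone (1,2-addition stops at the tetrahedral Li alkoxide, so no double addition) releases the α′-hydroxy ynone on protonation, and DBU-catalysed 5-endo-dig oxa-Michael addition of the tertiary C10 hydroxyl closes the 3(2H)-furanone; quaternary C10 and the Z-alkene of 7 are untouched.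

Step 5
Reactants: 10 tiglic acid [(E)-2-methylbut-2-enoic acid]
Product: 11 (R)-2-methylbutanoic acid
Conditions: Ru(OAc)2[(R)-H8-BINAP] (0.5 mol %), H2 (2 atm), MeOH, 15 °C
Reagents that add atoms: none
Why: Carboxylate-directed asymmetric hydrogenation of a trisubstituted acrylic acid (Noyori–Takaya type) sets the side-chain stereocentre as R from an achiral acid.

Step 6
Reactants: 9 furanone alcohol (free C8 hydroxyl); 11 (R)-2-methylbutanoic acid
Product: 12 (R)-1,1-dimethoxy-3-[(S)-2-methyl-3-oxo-5-((Z)-4-(triethylsilyloxy)but-2-en-2-yl)-2,3-dihydrofuran-2-yl]propan-2-yl (R)-2-methylbutanoate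
Conditions: EDC·HCl (1.5 equiv), DMAP (0.2 equiv), CH2Cl2, 0 to 23 °C
Reagents that add atoms: none
Why: Steglich esterification of the only free hydroxyl touches no stereocentre, and the α-branched alkanoic acid does not racemise under carbodiimide/DMAP at or below room temperature.

Step 7
Reactants: 12 acetal silyl ether ester
Product: 13 (R)-1-[(S)-5-((Z)-4-hydroxybut-2-en-2-yl)-2-methyl-3-oxo-2,3-dihydrofuran-2-yl]-3-oxopropan-2-yl (R)-2-methylbutanoate
Conditions: TFA/H2O (9:1), CH2Cl2, 0 °C
Reagents that add atoms: water, O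
Why: Acid-catalysed acetal hydrolysis and silyl ether cleavage in one operation (TFA because the neighbouring acyloxy group slows oxocarbenium formation); furanone, ester and Z-alkene are acid-stable and C8 is not enolised at 0 °C.

Step 8
Reactants: 14 trimethyl phosphonoacetate; 15 (iodomethyl)trimethylsilane
Product: 16 methyl 2-(dimethoxyphosphoryl)-3-(trimethylsilyl)propanoate (racemic)
Conditions: NaH (1.05 equiv), DME, 0 to 70 °C
Reagents that add atoms: none
Why: SN2 alkylation of the stabilised phosphonoacetate anion with a primary iodide gives the silylated Horner–Wadsworth–Emmons reagent.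

Step 9
Reactants: 13 hydroxy aldehyde; 16 methyl 2-(dimethoxyphosphoryl)-3-(trimethylsilyl)propanoate
Product: 17 methyl (R,Z)-5-[(S)-5-((Z)-4-hydroxybut-2-en-2-yl)-2-methyl-3-oxo-2,3-dihydrofuran-2-yl]-4-[(R)-2-methylbutanoyloxy]-2-[(trimethylsilyl)methyl]pent-2-enoate
Conditions: LiCl (1.5 equiv), DBU (1.3 equiv), MeCN, 0 to 23 °C
Reagents that add atoms: none
Why: Horner–Wadsworth–Emmons olefination under Masamune–Roush conditions is mild enough for the epimerisable α-acyloxy aldehyde and the free alcohol and forms C7=C11 mainly as the isomer with the ester trans to C8 (Z by CIP); a minor E isomer is removed by chromatography.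

Step 10
Reactants: 17 allylsilane alcohol
Product: 18 methyl (R,Z)-4-[(R)-2-methylbutanoyloxy]-5-[(S)-2-methyl-3-oxo-5-((Z)-4-oxobut-2-en-2-yl)-2,3-dihydrofuran-2-yl]-2-[(trimethylsilyl)methyl]pent-2-enoate
Conditions: TEMPO (10 mol %), PhI(OAc)2 (1.2 equiv), CH2Cl2, 23 °C
Reagents that add atoms: none
Why: Oxoammonium (TEMPO) oxidation converts the primary allylic alcohol into the Z-enal without Z/E isomerisation and without touching the electron-poor allylsilane.

Step 11
Reactants: 18 seco enal allylsilane
Product: 20 (6R,7R,8R,10S)-8-[(R)-2-methylbutanoyloxy]-1-oxo-3,10-epoxygermacra-2,4(Z),11(13)-trien-12,6-olide (CNP0174601.3), via silyl ether ester 19 (not isolated)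
Conditions: imidodiphosphorimidate Brønsted acid (3,3′-aryl binaphthyl backbones, N-triflyl; 5 mol %, as the single enantiomer giving 6R,7R) presilylated with methallyltrimethylsilane (5 mol %), 18 added by syringe pump over 10 h, toluene (final 1 mM), −60 °C; then p-TsOH·H2O (20 mol %), wet CH2Cl2, 23 °C
Reagents that add atoms: none
Why: Proposed new method: a catalyst-controlled macrocyclising Hosomi–Sakurai allylation in which the silylated imidodiphosphorimidate (a chiral silylium ion pair) silylates the enal oxygen, the confined anion leaves the Si face of the C6 oxocarbenium open, and the tethered allylsilane attacks through the Re face of C7 anti to silicon (SE2′) on the side where C9 leads the forming ring, with the acyloxy group turned outward, so that 6R and 7R (H6/H7 trans) are set, loss of silicon from the β-silyl cation gives the exocyclic methylene and returns Me3Si to the catalyst, and acid then cleaves the C6 silyl ether and closes the γ-lactone; the closest known reactions are the imidodiphosphorimidate-catalysed intermolecular Hosomi–Sakurai allylation of aldehydes and the Lewis acid- or fluoride-promoted cyclisation of ω-formyl 2-(alkoxycarbonyl)allylsilanes to ring-fused α-methylene-γ-butyrolactones, neither shown for a ten-membered ring or under catalyst control.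

**Compound list**
1 | 1,1-dimethoxypropan-2-one | CC(=O)C(OC)OC | starting material
2 | ethyl pyruvate | CCOC(=O)C(C)=O | starting material
3 | ethyl (S)-2-hydroxy-5,5-dimethoxy-2-methyl-4-oxopentanoate | CCOC(=O)[C@](C)(CC(=O)C(OC)OC)O | intermediate
4 | ethyl (2S,4R)-2,4-dihydroxy-5,5-dimethoxy-2-methylpentanoate | CCOC(=O)[C@](C)(C[C@@H](O)C(OC)OC)O | intermediate
5 | (3S,5R)-5-(dimethoxymethyl)-3-hydroxy-3-methyldihydrofuran-2(3H)-one | O=C1[C@](C)(C[C@@H](O1)C(OC)OC)O | intermediate
6 | (Z)-3-methylpent-2-en-4-yn-1-ol | C#C/C(C)=C\CO | starting material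
7 | (Z)-triethyl[(3-methylpent-2-en-4-yn-1-yl)oxy]silane | C#C/C(C)=C\CO[Si](CC)(CC)CC | intermediate
8 | (4S,6R)-4,6-dihydroxy-7,7-dimethoxy-4-methyl-1-[(Z)-4-(triethylsilyloxy)but-2-en-2-yl]hept-1-yn-3-one | CC[Si](CC)(CC)OC/C=C(/C)C#CC(=O)[C@](C)(C[C@@H](O)C(OC)OC)O | intermediate
9 | (S)-2-[(R)-2-hydroxy-3,3-dimethoxypropyl]-2-methyl-5-[(Z)-4-(triethylsilyloxy)but-2-en-2-yl]furan-3(2H)-one | CC[Si](CC)(CC)OC/C=C(/C)C1=CC(=O)[C@](C)(C[C@@H](O)C(OC)OC)O1 | intermediate
10 | tiglic acid | C/C=C(\C)C(=O)O | starting material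
11 | (R)-2-methylbutanoic acid | CC[C@@H](C)C(=O)O | intermediate
12 | (R)-1,1-dimethoxy-3-[(S)-2-methyl-3-oxo-5-((Z)-4-(triethylsilyloxy)but-2-en-2-yl)-2,3-dihydrofuran-2-yl]propan-2-yl (R)-2-methylbutanoate | CC[Si](CC)(CC)OC/C=C(/C)C1=CC(=O)[C@](C)(C[C@@H](OC(=O)[C@H](C)CC)C(OC)OC)O1 | intermediate
13 | (R)-1-[(S)-5-((Z)-4-hydroxybut-2-en-2-yl)-2-methyl-3-oxo-2,3-dihydrofuran-2-yl]-3-oxopropan-2-yl (R)-2-methylbutanoate | OC/C=C(/C)C1=CC(=O)[C@](C)(C[C@@H](OC(=O)[C@H](C)CC)C=O)O1 | intermediate
14 | trimethyl phosphonoacetate | COC(=O)CP(=O)(OC)OC | starting material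
15 | (iodomethyl)trimethylsilane | C[Si](C)(C)CI | starting material
16 | methyl 2-(dimethoxyphosphoryl)-3-(trimethylsilyl)propanoate (racemic) | COC(=O)C(C[Si](C)(C)C)P(=O)(OC)OC | intermediate
17 | methyl (R,Z)-5-[(S)-5-((Z)-4-hydroxybut-2-en-2-yl)-2-methyl-3-oxo-2,3-dihydrofuran-2-yl]-4-[(R)-2-methylbutanoyloxy]-2-[(trimethylsilyl)methyl]pent-2-enoate | OC/C=C(/C)C1=CC(=O)[C@](C)(C[C@@H](OC(=O)[C@H](C)CC)/C=C(/C(=O)OC)C[Si](C)(C)C)O1 | intermediate
18 | methyl (R,Z)-4-[(R)-2-methylbutanoyloxy]-5-[(S)-2-methyl-3-oxo-5-((Z)-4-oxobut-2-en-2-yl)-2,3-dihydrofuran-2-yl]-2-[(trimethylsilyl)methyl]pent-2-enoate | O=C/C=C(/C)C1=CC(=O)[C@](C)(C[C@@H](OC(=O)[C@H](C)CC)/C=C(/C(=O)OC)C[Si](C)(C)C)O1 | intermediate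
19 | methyl 2-[(6R,7R,8R,10S)-8-[(R)-2-methylbutanoyloxy]-1-oxo-6-(trimethylsilyloxy)-3,10-epoxygermacra-2,4(Z)-dien-7-yl]acrylate | C[Si](C)(C)O[C@@H]1/C=C(/C)C2=CC(=O)[C@](C)(C[C@@H](OC(=O)[C@H](C)CC)[C@H]1C(=C)C(=O)OC)O2 | intermediate
20 | (6R,7R,8R,10S)-8-[(R)-2-methylbutanoyloxy]-1-oxo-3,10-epoxygermacra-2,4(Z),11(13)-trien-12,6-olide (CNP0174601.3) | C=C1C(=O)O[C@@H]2/C=C(/C)C3=CC(=O)[C@](C)(C[C@@H](OC(=O)[C@H](C)CC)[C@@H]12)O3 | target

**Step count**
Total: 11 steps. Longest linear sequence: 8 steps (1, 2, 4, 6, 7, 9, 10, 11); steps 3, 5 and 8 are one-step side branches.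

**Three steps most likely to fail**

Step 11 (the proposed new macrocyclisation). Risks are oligomerisation, protodesilylation of the electron-poor allylsilane, 1,4-loss of the silyl and acyloxy groups to a diene, and the wrong C7 face, since C7 relative to C8 rests on substrate control.

Step 1 (cross-aldol of two ketones). Risks are self-aldol of the enolisable keto ester and modest enantioselectivity. The fallback replaces enamine catalysis by a chiral Lewis acid Mukaiyama aldol. It sets out from 1 and returns at 3. Me3SiOTf/Et3N converts 1 into the silyl enol ether 3,3-dimethoxy-2-(trimethylsilyloxy)prop-1-ene F1. This adds to 2 under Cu(OTf)2/(S,S)-tert-butyl-bis(oxazoline) (10 mol %, THF, −78 °C; two-point binding of the pyruvate) to give the silyl ether ethyl (S)-5,5-dimethoxy-2-methyl-4-oxo-2-(trimethylsilyloxy)pentanoate F2. Citric acid in MeOH removes the silyl group and gives 3.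

Step 2 (catalyst-controlled reduction next to a free tertiary hydroxyl). Risks are background reduction by the alkoxyborane formed at the C10 hydroxyl and a weak large/small distinction between the two ketone substituents, giving a poor C8 ratio. The fallback replaces borane chemistry by biocatalysis. It sets out from 3 and returns at 5. A ketoreductase from a commercial screening panel (NADP+, i-PrOH as hydride source, pH 7 buffer, 30 °C) reduces the ketone under enzyme control, indifferent to the free hydroxyl, to the same diol ester 4, and DBU closes the lactone as before. The sequence makes no new compound, none F0.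

**Further compounds**
F1 | step 1 | 3,3-dimethoxy-2-(trimethylsilyloxy)prop-1-ene | C=C(O[Si](C)(C)C)C(OC)OC
F2 | step 1 | ethyl (S)-5,5-dimethoxy-2-methyl-4-oxo-2-(trimethylsilyloxy)pentanoate | CCOC(=O)[C@](C)(CC(=O)C(OC)OC)O[Si](C)(C)C
F0 | step 2 | none | none
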